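## Retrosynthetic overview

1. Target ⇐ oxidation of the C3 carbinol ⇐ methyl addition to a C7 ketone ⇐ aldol condensation and conjugate reduction that join benzoxepinone enone 8 (C13) and hydroazulenyl-acetaldehyde 30 (C16) within the two-carbon linker.
2. West half 8: the oxepane and then the cyclohexanone close in one epoxide-opening cascade of the Shi-derived diepoxide of geranylacetone. The C8=C9 enone is added so that only C6 can be enolised.
3. East half 30: the side chain comes from an Eschenmoser–Claisen rearrangement of a C7 allylic alcohol, which a ketoreductase makes from enone 26.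
4. Enone 26 ⇐ gem-dimethylation and 1,3-carbonyl transposition of a cycloheptenone ⇐ one-carbon ring expansion of the six-membered ring of a catalytic asymmetric Diels–Alder adduct of cyclopentenone.
5. Ring order: east, five-membered ring (from cyclopentenone) → six → seven; west, seven-membered ether → six-membered carbocycle; fragment union last.

## Assumptions

- Locants follow 1-benzoxepine numbering (O1, C2 … C9a) for the western bicycle and azulene numbering (C1 … C8a) for the eastern one.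
- Compound 1 is used as the pure (E)-isomer.
- The (S)-configured oxazaborolidinium catalyst of step 8 is taken to give the (3aR,7aS) adduct; if the facial sense is the opposite, the (R)-catalyst is used with no other change.
- A ketoreductase giving the (7R)-alcohol in step 21 is found by screening an enzyme panel.

## Route

**Step 1**
Reactants: 1 (5E)-6,10-dimethylundeca-5,9-dien-2-one ((E)-geranylacetone)
Product: 2 4-[(2S,3S)-3-{2-[(2S)-3,3-dimethyloxiran-2-yl]ethyl}-3-methyloxiran-2-yl]butan-2-one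
Conditions: ent-Shi ketone C12H18O6 (L-fructose-derived, 30 mol %), KHSO5, K2CO3, Bu4NHSO4, MeCN–CH2(OMe)2–aq. Na2B4O7, 0 °C
Reagents that add atoms: potassium peroxymonosulfate, [K+].[O-]S(=O)(=O)OO
Why: Shi asymmetric epoxidation, in which the chiral dioxirane transfers oxygen to both trisubstituted alkenes through a spiro transition state, and the L-series ketone gives the (S)-configured CH centres (first stereocentres, set by catalysis).

**Step 2**
Reactants: 2 diepoxy ketone
Product: 3 tert-butyl({4-[(2S,3S)-3-{2-[(2S)-3,3-dimethyloxiran-2-yl]ethyl}-3-methyloxiran-2-yl]but-1-en-2-yl}oxy)dimethylsilane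
Conditions: LiN(i-Pr)2, THF, −78 °C; TBSCl, DMPU, −78 → 0 °C
Reagents that add atoms: tert-butyldimethylsilyl chloride, CC(C)(C)[Si](C)(C)Cl
Why: Kinetic deprotonation at the methyl group and O-silylation give the terminal silyl enol ether, while the epoxides are inert to the amide base at −78 °C.

**Step 3**
Reactants: 3 diepoxy silyl enol ether
Product: 5 (3S,5aS,9aS)-3-hydroxy-2,2,5a-trimethyloctahydro-1-benzoxepin-7(2H)-one, via trimethylsilyl ether 4 (not isolated)
Conditions: TMSOTf, 2,6-di-tert-butyl-4-methylpyridine, CH2Cl2, −78 °C; aq. NaHCO3; then 1 M HCl, THF, 0 °C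
Reagents that add atoms: none
Why: Tandem oxa-/carbacyclisation: the silylated terminal epoxide is opened 7-endo at its tertiary carbon by the internal epoxide oxygen, and the resulting epoxonium ion is opened with inversion at C5a by the enol silane through a chair, so the (E)-epoxide geometry gives the trans ring fusion (5aS,9aS).

**Step 4**
Reactants: 5 hydroxy ketone
Product: 6 (3S,5aS,9aS)-3-(tert-butyldimethylsilyloxy)-2,2,5a-trimethyloctahydro-1-benzoxepin-7(2H)-one
Conditions: TBSOTf, 2,6-lutidine, CH2Cl2, −78 °C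
Reagents that add atoms: tert-butyldimethylsilyl triflate, CC(C)(C)[Si](C)(C)OS(=O)(=O)C(F)(F)F
Why: Silyl triflate protection of the hindered secondary alcohol next to the gem-dimethyl carbon, with the ketone untouched at low temperature.

**Step 5**
Reactants: 6 silyl ether ketone
Product: 7 [(3S,5aS,9aS)-3-(tert-butyldimethylsilyloxy)-2,2,5a-trimethyl-2,3,4,5,5a,6,9,9a-octahydro-1-benzoxepin-7-yl]oxy-trimethylsilane (C7=C8 enol ether)
Conditions: LiN(i-Pr)2, THF, −78 °C; TMSCl
Reagents that add atoms: trimethylsilyl chloride, C[Si](C)(C)Cl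
Why: Kinetic enolisation goes to C8 and not to the neopentyl C6; any C6 enol ether cannot be dehydrogenated in step 6 and returns to 6.

**Step 6**
Reactants: 7 trimethylsilyl enol ether
Product: 8 (3S,5aS,9aS)-3-(tert-butyldimethylsilyloxy)-2,2,5a-trimethyl-3,4,5,5a,6,9a-hexahydro-1-benzoxepin-7(2H)-one (C8=C9 enone)
Conditions: Pd(OAc)2 (1.05 equiv), MeCN, rt
Reagents that add atoms: none
Why: Saegusa–Ito oxidation (oxa-π-allyl palladium, β-hydride elimination from C9) gives the only possible enone because C5a is quaternary, which leaves C6 as the sole enolisable position.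

**Step 7**
Reactants: 9 but-3-en-2-one
Product: 10 2-(triisopropylsilyloxy)buta-1,3-diene
Conditions: TIPSOTf, Et3N, Et2O, 0 °C → rt
Reagents that add atoms: triisopropylsilyl triflate, CC(C)[Si](C(C)C)(C(C)C)OS(=O)(=O)C(F)(F)F
Why: Soft enolisation and O-silylation of the methyl ketone give the acid-tolerant silyloxy diene.

**Step 8**
Reactants: 11 cyclopent-2-en-1-one; 10 2-(triisopropylsilyloxy)buta-1,3-diene
Product: 12 (3aR,7aS)-5-(triisopropylsilyloxy)-2,3,3a,4,7,7a-hexahydro-1H-inden-1-one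
Conditions: (S)-1-(2-methylphenyl)-3,3-diphenyl-tetrahydropyrrolo[1,2-c][1,3,2]oxazaborole C24H24BNO·HNTf2 (20 mol %), CH2Cl2, −78 → −20 °C
Reagents that add atoms: none
Why: Catalytic asymmetric Diels–Alder reaction in which the protonated oxazaborolidine activates and shields the enone; the diene adds suprafacially with para regiochemistry, which fixes the cis ring fusion and both ring-fusion centres.

**Step 9**
Reactants: 12 Diels–Alder adduct
Product: 13 (3aR,7aS)-configured tricyclic ketone, cyclopropane fused across C5–C6 of 12 with OSi(i-Pr)3 on the cyclopropane carbon C5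
Conditions: Et2Zn, CH2I2, CH2Cl2, 0 °C
Reagents that add atoms: diiodomethane, ICI
Why: Simmons–Smith (Furukawa) cyclopropanation of the electron-rich silyl enol ether; the ketone is inert and the new cyclopropane centres are destroyed in step 13.

**Step 10**
Reactants: 13 cyclopropyl ketone
Product: 14 1-methylidene analogue of 13
Conditions: Ph3PCH3Br, KOt-Bu, THF, 0 °C → rt
Reagents that add atoms: methyltriphenylphosphonium bromide, [Br-].C[P+](c1ccccc1)(c1ccccc1)c1ccccc1
Why: Wittig methylenation of the only carbonyl; the cis-fused hydrindan-1-one is the more stable epimer, so C7a is not at risk.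

**Step 11**
Reactants: 14 exocyclic alkene
Product: 15 spiro-epoxide at C1 of 14 with the epoxide oxygen cis to H-7a
Conditions: mCPBA, NaHCO3, CH2Cl2, 0 °C
Reagents that add atoms: 3-chloroperbenzoic acid, OOC(=O)c1cccc(Cl)c1
Why: Prilezhaev epoxidation from the convex face of the cis-fused bicycle delivers oxygen syn to the ring-fusion hydrogens, which sets the C1 configuration of the later tertiary carbinol.

**Step 12**
Reactants: 15 spiro-epoxide
Product: 16 C1 methyl carbinol (tertiary OH cis to H-7a) of the silyloxycyclopropane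
Conditions: LiEt3BH, THF, 0 °C → rt
Reagents that add atoms: none
Why: SN2 hydride opening at the unhindered epoxide CH2 gives the tertiary alcohol with C1 unchanged.

**Step 13**
Reactants: 16 silyloxycyclopropane alcohol
Product: 18 (1S,3aR,8aS)-1-hydroxy-1-methyl-2,3,3a,4,8,8a-hexahydroazulen-5(1H)-one, via chloro ketone 17 (not isolated)
Conditions: FeCl3, pyridine, DMF, 0 °C → rt; then NaOAc, MeOH, 65 °C
Reagents that add atoms: none
Why: Ito–Saegusa ring expansion: one-electron oxidation cleaves the internal cyclopropane bond to the secondary β-keto radical, which takes chlorine, and E1cB loss of HCl gives the cycloheptenone with the carbonyl at the former silyloxy carbon.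

**Step 14**
Reactants: 18 hydroxy enone
Product: 19 (1S,3aR,8aS)-1-methyl-1-(triethylsilyloxy)-2,3,3a,4,8,8a-hexahydroazulen-5(1H)-one
Conditions: TESOTf, 2,6-lutidine, CH2Cl2, −78 °C
Reagents that add atoms: triethylsilyl triflate, CC[Si](CC)(CC)OS(=O)(=O)C(F)(F)F
Why: Silyl triflate protection of the tertiary alcohol.

**Step 15**
Reactants: 19 enone
Product: 21 4,4-dimethyl derivative of 19, via monomethyl enone 20 (not isolated)
Conditions: LiN(i-Pr)2, THF, −78 °C; MeI; then LiN(i-Pr)2, −78 °C; MeI, DMPU, → 0 °C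
Reagents that add atoms: iodomethane, CI
Why: Kinetic α′-deprotonation of the enone (cross-conjugated enolate) and alkylation, done twice at C4, the only α′ carbon; C4 carries no stereocentre afterwards.

**Step 16**
Reactants: 21 gem-dimethyl enone
Product: 22 1,4,4-trimethyl-1-(triethylsilyloxy)octahydroazulen-5(1H)-one (ring-fusion and C1 configuration as in 19)
Conditions: H2 (1 atm), Pd/C, EtOAc, rt
Reagents that add atoms: none
Why: Heterogeneous hydrogenation of the only C=C bond.

**Step 17**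
Reactants: 22 saturated ketone
Product: 23 6-methyl derivative of 22 (C6 epimers)
Conditions: LiN(i-Pr)2, THF, −78 °C; MeI, → 0 °C
Reagents that add atoms: iodomethane, CI
Why: Enolate alkylation; the ketone can enolise only towards C6 because C4 is quaternary, and the new centre is removed in step 18.

**Step 18**
Reactants: 23 α-methyl ketone
Product: 24 1,4,4,6-tetramethyl-1-(triethylsilyloxy)-1,2,3,3a,4,7,8,8a-octahydroazulen-5-yl trifluoromethanesulfonate
Conditions: KN(SiMe3)2, THF, −78 → 0 °C; N-(5-chloropyridin-2-yl)bis(trifluoromethanesulfonyl)imide, −78 °C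
Reagents that add atoms: N-(5-chloropyridin-2-yl)bis(trifluoromethanesulfonyl)imide (Comins' reagent), FC(F)(F)S(=O)(=O)N(c1ccc(Cl)cn1)S(=O)(=O)C(F)(F)F
Why: O-triflation of the only possible enolate gives the tetrasubstituted enol triflate regiospecifically.

**Step 19**
Reactants: 24 enol triflate
Product: 25 (1S,3aS,8aS)-1,4,4,6-tetramethyl-1-(triethylsilyloxy)-1,2,3,3a,4,7,8,8a-octahydroazulene (C5=C6 alkene)
Conditions: Pd(OAc)2 (5 mol %), PPh3, HCO2H, Bu3N, DMF, 60 °C
Reagents that add atoms: none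
Why: Palladium-catalysed formate reduction of the enol triflate (oxidative addition, hydride from formate, reductive elimination) removes the C5 oxygen and leaves the trisubstituted alkene.

**Step 20**
Reactants: 25 alkene
Product: 26 (1S,3aS,8aS)-1,4,4,6-tetramethyl-1-(triethylsilyloxy)-2,3,3a,4,8,8a-hexahydroazulen-7(1H)-one
Conditions: CrO3, 3,5-dimethylpyrazole, CH2Cl2, −20 °C
Reagents that add atoms: chromium trioxide, O=[Cr](=O)=O
Why: Allylic C–H oxidation: C7 is the only ring allylic methylene (C4 is quaternary) and oxygen enters at the unhindered allyl terminus, which completes a 1,3-carbonyl transposition to the 6-methyl enone.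

**Step 21**
Reactants: 26 enone
Product: 27 (1S,3aS,7R,8aS)-1,4,4,6-tetramethyl-1-(triethylsilyloxy)-1,2,3,3a,4,7,8,8a-octahydroazulen-7-ol
Conditions: ketoreductase, NADP+ (cat.), i-PrOH, phosphate buffer pH 7, DMSO (5 %), 30 °C
Reagents that add atoms: none
Why: Enzymatic carbonyl reduction: the ketoreductase delivers the NADPH hydride to one face of the enone carbonyl under enzyme control, giving the (7R)-alcohol with OH on the face opposite the ring-fusion hydrogens; isopropanol recycles the cofactor.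

**Step 22**
Reactants: 27 allylic alcohol
Product: 29 2-[(1S,3aS,5R,8aS)-1,4,4,6-tetramethyl-1-(triethylsilyloxy)-1,2,3,3a,4,5,8,8a-octahydroazulen-5-yl]-N,N-dimethylacetamide, via ketene N,O-acetal 28 (not isolated)
Conditions: MeC(OMe)2NMe2, xylene, 140 °C, MeOH distilled off
Reagents that add atoms: N,N-dimethylacetamide dimethyl acetal, CC(OC)(OC)N(C)C
Why: Eschenmoser–Claisen rearrangement: the suprafacial [3,3] shift forms the C5–C bond on the face that held the C7–O bond (syn to the five-membered ring), so C5 is set as R by chirality transfer and the C6=C7 alkene lands in its final place.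

**Step 23**
Reactants: 29 amide
Product: 30 2-[(1S,3aS,5R,8aS)-1,4,4,6-tetramethyl-1-(triethylsilyloxy)-1,2,3,3a,4,5,8,8a-octahydroazulen-5-yl]acetaldehyde
Conditions: Cp2Zr(H)Cl, THF, rt
Reagents that add atoms: none
Why: Hydrozirconation of the tertiary amide carbonyl gives a zirconated hemiaminal that releases the aldehyde on work-up without over-reduction; the trisubstituted alkene is inert.

**Step 24**
Reactants: 8 benzoxepinone enone; 30 hydroazulenyl-acetaldehyde
Product: 31 aldol adduct, 8 bearing at C6 a 1-hydroxy-2-(hydroazulen-5-yl)ethyl group (epimers at C6 and at the carbinol)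
Conditions: LiN(i-Pr)2, THF, −78 °C (8); then 30, −78 °C
Reagents that add atoms: none
Why: Directed aldol addition: kinetic α′-deprotonation of the enone can occur only at C6, and the lithium enolate adds to the unhindered aldehyde faster than proton transfer.

**Step 25**
Reactants: 31 aldol adduct
Product: 33 cross-conjugated dienone with a C6 exocyclic 2-(hydroazulen-5-yl)ethylidene group (E/Z mixture), via mesylate 32 (not isolated)
Conditions: MsCl, Et3N, CH2Cl2, 0 °C; then DBU, rt
Reagents that add atoms: none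
Why: Mesylation and E1cB elimination of the β-hydroxy ketone; the alkene geometry is irrelevant.

**Step 26**
Reactants: 33 dienone
Product: 35 (3S,5aS,6S,9aS)-3-(tert-butyldimethylsilyloxy)-2,2,5a-trimethyl-6-{2-[(1S,3aS,5R,8aS)-1,4,4,6-tetramethyl-1-(triethylsilyloxy)-1,2,3,3a,4,5,8,8a-octahydroazulen-5-yl]ethyl}octahydro-1-benzoxepin-7(2H)-one, via epimer mixture 34 (not isolated)
Conditions: [(Ph3P)CuH]6, benzene, H2O, rt; aq. NH4Cl; then K2CO3, MeOH, rt
Reagents that add atoms: none
Why: Copper hydride conjugate reduction saturates both enone C=C bonds and spares the isolated trisubstituted alkene; base equilibration then places the C6 side chain equatorial (6S).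

**Step 27**
Reactants: 35 ketone
Product: 36 (3S,5aS,6S,7R,9aS)-3-(tert-butyldimethylsilyloxy)-2,2,5a,7-tetramethyl-6-{2-[(1S,3aS,5R,8aS)-1,4,4,6-tetramethyl-1-(triethylsilyloxy)-1,2,3,3a,4,5,8,8a-octahydroazulen-5-yl]ethyl}decahydro-1-benzoxepin-7-ol
Conditions: MeLi, CeCl3, THF, −78 °C
Reagents that add atoms: methyllithium, [Li]C
Why: Non-basic organocerium 1,2-addition; equatorial attack, away from the axial C5a methyl, gives the axial hydroxyl and equatorial methyl (7R).

**Step 28**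
Reactants: 36 bis-silyl ether
Product: 37 (3S,5aS,6S,7R,9aS)-6-{2-[(1S,3aS,5R,8aS)-1-hydroxy-1,4,4,6-tetramethyl-1,2,3,3a,4,5,8,8a-octahydroazulen-5-yl]ethyl}-2,2,5a,7-tetramethyldecahydro-1-benzoxepine-3,7-diol
Conditions: Bu4NF, THF, 50 °C
Reagents that add atoms: none
Why: Fluoride cleaves both silyl ethers under basic conditions that do not ionise the tertiary alcohols.

**Step 29**
Reactants: 37 triol
Product: 38 target, (5aS,6S,7R,9aS)-7-hydroxy-6-{2-[(1S,3aS,5R,8aS)-1-hydroxy-1,4,4,6-tetramethyl-1,2,3,3a,4,5,8,8a-octahydroazulen-5-yl]ethyl}-2,2,5a,7-tetramethyloctahydro-1-benzoxepin-3(2H)-one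
Conditions: Dess–Martin periodinane, NaHCO3, CH2Cl2, rt
Reagents that add atoms: none
Why: Dess–Martin oxidation of the only secondary alcohol; the two tertiary alcohols cannot be oxidised and no stereocentre is touched.

## Compound list

1 | (5E)-6,10-dimethylundeca-5,9-dien-2-one | CC(C)=CCC/C(C)=C/CCC(C)=O | starting material
2 | 4-[(2S,3S)-3-{2-[(2S)-3,3-dimethyloxiran-2-yl]ethyl}-3-methyloxiran-2-yl]butan-2-one | CC1(C)O[C@H]1CC[C@]1(C)O[C@H]1CCC(C)=O | intermediate
3 | tert-butyldimethylsilyl enol ether of 2 (terminal C=CH2) | CC1(C)O[C@H]1CC[C@]1(C)O[C@H]1CCC(=C)O[Si](C)(C)C(C)(C)C | intermediate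
4 | (3S,5aS,9aS)-2,2,5a-trimethyl-3-(trimethylsilyloxy)octahydro-1-benzoxepin-7(2H)-one | O=C1C[C@]2(C)CC[C@H](O[Si](C)(C)C)C(C)(C)O[C@H]2CC1 | intermediate (not isolated)
5 | (3S,5aS,9aS)-3-hydroxy-2,2,5a-trimethyloctahydro-1-benzoxepin-7(2H)-one | O=C1C[C@]2(C)CC[C@H](O)C(C)(C)O[C@H]2CC1 | intermediate
6 | (3S,5aS,9aS)-3-(tert-butyldimethylsilyloxy)-2,2,5a-trimethyloctahydro-1-benzoxepin-7(2H)-one | O=C1C[C@]2(C)CC[C@H](O[Si](C)(C)C(C)(C)C)C(C)(C)O[C@H]2CC1 | intermediate
7 | C7=C8 trimethylsilyl enol ether of 6 | C[Si](C)(C)OC1=CC[C@@H]2OC(C)(C)[C@@H](O[Si](C)(C)C(C)(C)C)CC[C@@]2(C)C1 | intermediate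
8 | (3S,5aS,9aS)-3-(tert-butyldimethylsilyloxy)-2,2,5a-trimethyl-3,4,5,5a,6,9a-hexahydro-1-benzoxepin-7(2H)-one | O=C1C[C@]2(C)CC[C@H](O[Si](C)(C)C(C)(C)C)C(C)(C)O[C@H]2C=C1 | intermediate
9 | but-3-en-2-one | CC(=O)C=C | starting material
10 | 2-(triisopropylsilyloxy)buta-1,3-diene | C=CC(=C)O[Si](C(C)C)(C(C)C)C(C)C | intermediate
11 | cyclopent-2-en-1-one | O=C1CCC=C1 | starting material
12 | (3aR,7aS)-5-(triisopropylsilyloxy)-2,3,3a,4,7,7a-hexahydro-1H-inden-1-one | O=C1CC[C@@H]2CC(O[Si](C(C)C)(C(C)C)C(C)C)=CC[C@H]12 | intermediate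
13 | cyclopropane fused across C5–C6 of 12, OSi(i-Pr)3 on C5 (cyclopropane epimers not defined) | O=C1CC[C@@H]2CC3(O[Si](C(C)C)(C(C)C)C(C)C)CC3C[C@H]12 | intermediate
14 | 1-methylidene analogue of 13 | C=C1CC[C@@H]2CC3(O[Si](C(C)C)(C(C)C)C(C)C)CC3C[C@H]12 | intermediate
15 | spiro-epoxide of 14, oxygen cis to H-7a | C1O[C@]12CC[C@@H]3CC4(O[Si](C(C)C)(C(C)C)C(C)C)CC4C[C@H]23 | intermediate
16 | C1 methyl carbinol from 15, OH cis to H-7a | C[C@]1(O)CC[C@@H]2CC3(O[Si](C(C)C)(C(C)C)C(C)C)CC3C[C@H]12 | intermediate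
17 | 7-chloro-1-hydroxy-1-methyloctahydroazulen-5(1H)-one (C7 epimers) | C[C@]1(O)CC[C@@H]2CC(=O)CC(Cl)C[C@H]12 | intermediate (not isolated)
18 | (1S,3aR,8aS)-1-hydroxy-1-methyl-2,3,3a,4,8,8a-hexahydroazulen-5(1H)-one | C[C@]1(O)CC[C@@H]2CC(=O)C=CC[C@H]12 | intermediate
19 | (1S,3aR,8aS)-1-methyl-1-(triethylsilyloxy)-2,3,3a,4,8,8a-hexahydroazulen-5(1H)-one | C[C@]1(O[Si](CC)(CC)CC)CC[C@@H]2CC(=O)C=CC[C@H]12 | intermediate
20 | 4-methyl derivative of 19 (C4 epimers) | C[C@]1(O[Si](CC)(CC)CC)CC[C@@H]2C(C)C(=O)C=CC[C@H]12 | intermediate (not isolated)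
21 | 4,4-dimethyl derivative of 19 | C[C@]1(O[Si](CC)(CC)CC)CC[C@@H]2C(C)(C)C(=O)C=CC[C@H]12 | intermediate
22 | 1,4,4-trimethyl-1-(triethylsilyloxy)octahydroazulen-5(1H)-one | C[C@]1(O[Si](CC)(CC)CC)CC[C@@H]2C(C)(C)C(=O)CCC[C@H]12 | intermediate
23 | 6-methyl derivative of 22 (C6 epimers) | C[C@]1(O[Si](CC)(CC)CC)CC[C@@H]2C(C)(C)C(=O)C(C)CC[C@H]12 | intermediate
24 | C5 enol triflate of 23 (C5=C6) | C[C@]1(O[Si](CC)(CC)CC)CC[C@@H]2C(C)(C)C(OS(=O)(=O)C(F)(F)F)=C(C)CC[C@H]12 | intermediate
25 | (1S,3aS,8aS)-1,4,4,6-tetramethyl-1-(triethylsilyloxy)-1,2,3,3a,4,7,8,8a-octahydroazulene | C[C@]1(O[Si](CC)(CC)CC)CC[C@@H]2C(C)(C)C=C(C)CC[C@H]12 | intermediate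
26 | (1S,3aS,8aS)-1,4,4,6-tetramethyl-1-(triethylsilyloxy)-2,3,3a,4,8,8a-hexahydroazulen-7(1H)-one | C[C@]1(O[Si](CC)(CC)CC)CC[C@@H]2C(C)(C)C=C(C)C(=O)C[C@H]12 | intermediate
27 | (1S,3aS,7R,8aS)-1,4,4,6-tetramethyl-1-(triethylsilyloxy)-1,2,3,3a,4,7,8,8a-octahydroazulen-7-ol | C[C@]1(O[Si](CC)(CC)CC)CC[C@@H]2C(C)(C)C=C(C)[C@H](O)C[C@H]12 | intermediate
28 | 7-O-[1-(dimethylamino)ethenyl] ether of 27 | C[C@]1(O[Si](CC)(CC)CC)CC[C@@H]2C(C)(C)C=C(C)[C@H](OC(=C)N(C)C)C[C@H]12 | intermediate (not isolated)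
29 | 2-[(1S,3aS,5R,8aS)-1,4,4,6-tetramethyl-1-(triethylsilyloxy)-1,2,3,3a,4,5,8,8a-octahydroazulen-5-yl]-N,N-dimethylacetamide | CC1=CC[C@H]2[C@H](CC[C@]2(C)O[Si](CC)(CC)CC)C(C)(C)[C@@H]1CC(=O)N(C)C | intermediate
30 | 2-[(1S,3aS,5R,8aS)-1,4,4,6-tetramethyl-1-(triethylsilyloxy)-1,2,3,3a,4,5,8,8a-octahydroazulen-5-yl]acetaldehyde | CC1=CC[C@H]2[C@H](CC[C@]2(C)O[Si](CC)(CC)CC)C(C)(C)[C@@H]1CC=O | intermediate
31 | aldol adduct of 8 (C6) and 30 (epimers at C6 and carbinol) | O=C1C(C(O)C[C@@H]3C(C)=CC[C@H]4[C@H](CC[C@]4(C)O[Si](CC)(CC)CC)C3(C)C)[C@]2(C)CC[C@H](O[Si](C)(C)C(C)(C)C)C(C)(C)O[C@H]2C=C1 | intermediate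
32 | methanesulfonate of 31 | O=C1C(C(OS(C)(=O)=O)C[C@@H]3C(C)=CC[C@H]4[C@H](CC[C@]4(C)O[Si](CC)(CC)CC)C3(C)C)[C@]2(C)CC[C@H](O[Si](C)(C)C(C)(C)C)C(C)(C)O[C@H]2C=C1 | intermediate (not isolated)
33 | C6-alkylidene cross-conjugated dienone (E/Z) | O=C1C(=CC[C@@H]3C(C)=CC[C@H]4[C@H](CC[C@]4(C)O[Si](CC)(CC)CC)C3(C)C)[C@]2(C)CC[C@H](O[Si](C)(C)C(C)(C)C)C(C)(C)O[C@H]2C=C1 | intermediate
34 | saturated C7 ketone, C6 epimer mixture | O=C1C(CC[C@@H]3C(C)=CC[C@H]4[C@H](CC[C@]4(C)O[Si](CC)(CC)CC)C3(C)C)[C@]2(C)CC[C@H](O[Si](C)(C)C(C)(C)C)C(C)(C)O[C@H]2CC1 | intermediate (not isolated)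
35 | (3S,5aS,6S,9aS) C7 ketone, side chain equatorial | O=C1[C@@H](CC[C@@H]3C(C)=CC[C@H]4[C@H](CC[C@]4(C)O[Si](CC)(CC)CC)C3(C)C)[C@]2(C)CC[C@H](O[Si](C)(C)C(C)(C)C)C(C)(C)O[C@H]2CC1 | intermediate
36 | (3S,5aS,6S,7R,9aS) C7 tertiary alcohol, bis-silyl ether | C[C@]1(O)[C@@H](CC[C@@H]3C(C)=CC[C@H]4[C@H](CC[C@]4(C)O[Si](CC)(CC)CC)C3(C)C)[C@]2(C)CC[C@H](O[Si](C)(C)C(C)(C)C)C(C)(C)O[C@H]2CC1 | intermediate
37 | triol (C3 secondary, C7 and azulene C1 tertiary alcohols) | C[C@]1(O)[C@@H](CC[C@@H]3C(C)=CC[C@H]4[C@H](CC[C@]4(C)O)C3(C)C)[C@]2(C)CC[C@H](O)C(C)(C)O[C@H]2CC1 | intermediate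
38 | CNP0194989.3 | CC1=CC[C@H]2[C@H](CC[C@]2(C)O)C(C)(C)[C@@H]1CC[C@H]1[C@]2(C)CCC(=O)C(C)(C)O[C@H]2CC[C@@]1(C)O | target

## Step count and risks

Total: 29 steps. Longest linear sequence: 23 steps (steps 7–23, then 24–29); the western branch (steps 1–6) is 6 steps.

**Step 3 (epoxide-opening cascade).** Competing hydride shifts or premature enol ether loss can lower the yield. The fallback sets out from 2 and comes back at 5. Ketone 2 is converted with KN(SiMe3)2 and PhNTf2 into the kinetic enol triflate F1. Coupling with Me3SiCH2MgCl under Pd(PPh3)4 catalysis gives the 2-substituted allylsilane F2, a stronger terminator that cannot be hydrolysed back to a ketone. BF3·OEt2 in CH2Cl2 at −78 °C then gives the 7-methylidene bicyclic alcohol F3, and ozonolysis (O3, then Me2S) returns hydroxy ketone 5.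

**Step 20 (allylic oxidation).** Over-oxidation or attack at the methyl group is possible. The fallback sets out from 25 and comes back at 26. A selenium dioxide ene/[2,3] sequence (SeO2 cat., t-BuOOH, CH2Cl2) hydroxylates C7 without allylic transposition to give the allylic alcohol F4 as C7 epimers. MnO2 then oxidises both epimers to enone 26, so the C7 configuration is still set by the ketoreductase.

**Step 22 (Eschenmoser–Claisen).** The new bond forms at a neopentyl carbon on the concave face, and diene formation may compete at 140 °C. The fallback sets out from 27 and comes back at 30. KH and Bu3SnCH2I give the stannylmethyl ether F5. Tin–lithium exchange with n-BuLi at −78 °C triggers a [2,3]-Wittig–Still shift through a five-membered transition state, equally suprafacial, to the C5 hydroxymethyl compound F6. Dess–Martin oxidation gives the aldehyde F7, used crude. Ph3P=CHOMe gives the enol ether F8, and Hg(OAc)2 in aqueous THF followed by KI unveils aldehyde 30.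

## Further compounds

F1 | step 3 | 4-[(2S,3S)-3-{2-[(2S)-3,3-dimethyloxiran-2-yl]ethyl}-3-methyloxiran-2-yl]but-1-en-2-yl trifluoromethanesulfonate | CC1(C)O[C@H]1CC[C@]1(C)O[C@H]1CCC(=C)OS(=O)(=O)C(F)(F)F
F2 | step 3 | trimethyl({2-methylidene-4-[(2S,3S)-3-{2-[(2S)-3,3-dimethyloxiran-2-yl]ethyl}-3-methyloxiran-2-yl]butyl})silane | CC1(C)O[C@H]1CC[C@]1(C)O[C@H]1CCC(=C)C[Si](C)(C)C
F3 | step 3 | (3S,5aS,9aS)-2,2,5a-trimethyl-7-methylidenedecahydro-1-benzoxepin-3-ol | C=C1C[C@]2(C)CC[C@H](O)C(C)(C)O[C@H]2CC1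
F4 | step 20 | 1,4,4,6-tetramethyl-1-(triethylsilyloxy)-1,2,3,3a,4,7,8,8a-octahydroazulen-7-ol (C7 epimers) | C[C@]1(O[Si](CC)(CC)CC)CC[C@@H]2C(C)(C)C=C(C)C(O)C[C@H]12
F5 | step 22 | 7-O-(tributylstannylmethyl) ether of 27 | C[C@]1(O[Si](CC)(CC)CC)CC[C@@H]2C(C)(C)C=C(C)[C@H](OC[Sn](CCCC)(CCCC)CCCC)C[C@H]12
F6 | step 22 | [(1S,3aS,5R,8aS)-1,4,4,6-tetramethyl-1-(triethylsilyloxy)-1,2,3,3a,4,5,8,8a-octahydroazulen-5-yl]methanol | CC1=CC[C@H]2[C@H](CC[C@]2(C)O[Si](CC)(CC)CC)C(C)(C)[C@@H]1CO
F7 | step 22 | (1S,3aS,5R,8aS)-1,4,4,6-tetramethyl-1-(triethylsilyloxy)-1,2,3,3a,4,5,8,8a-octahydroazulene-5-carbaldehyde | CC1=CC[C@H]2[C@H](CC[C@]2(C)O[Si](CC)(CC)CC)C(C)(C)[C@@H]1C=O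
F8 | step 22 | 5-(2-methoxyethenyl) analogue of F7 (E/Z) | CC1=CC[C@H]2[C@H](CC[C@]2(C)O[Si](CC)(CC)CC)C(C)(C)[C@@H]1C=COC
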